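**Plan**

1. Numbering: C1 is the ring carbon that carries the vanillate, then C2=C3(CH3), C4(OH), C5, C6=C7(CH3), C8, C9, C10 and C11 = C(CH3)2. The crowded C1–C11 ring bond is the 1,6-bond of the six-carbon array C1–C2–C3/C9–C10–C11, so one added C3–C9 bond folds the 11-membered ring into a cyclohept-4-enol that holds a 3-hydroxy-1,5-diene.
2. Retrosynthesis, in order: the acyl C–O bond of the vanillate; C9 methylene back to a ketone; C1–C11 with C3–C9 drawn in (retro anionic oxy-Cope); the enol-ether C1–O bond and C1=C2; the ring alkene C6=C7; C9–C10 and C9–C8; C3–C9 and C3–CH3; C5–C6.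
3. Forward: the C2–C6 hydroxy ester chain is made first and C3 is made quaternary. C9 is then extended by methallyl and isobutenyl groups, and the seven-membered ring is closed by metathesis. After the E enol ether is installed, the 11-membered ring arises by four-carbon ring expansion. C9 is deoxygenated and the C1 hydroxyl acylated last.
4. Stereochemistry: C4 comes from the purchased epoxy ester 1. C3 comes from two chelate-controlled enolate alkylations next to C4, and C9 from a chelate-controlled alkenyl addition next to C3. C1 (R) and the E C2=C3 alkene come from chair chirality transfer in the key step. The Z C6=C7 alkene is fixed by the seven-membered ring.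

Key step: step 15

Assumption: ethyl (R)-3,4-epoxybutanoate (1) is taken as a catalogue compound available as the single enantiomer.

**Route**

Step 1
Reactants: 1 ethyl 2-[(2R)-oxiran-2-yl]acetate; 2 vinylmagnesium bromide
Product: 3 ethyl (3S)-3-hydroxyhex-5-enoate
Conditions: CuI (10 mol%), THF, −78 to −30 °C; aq. NH4Cl
Reagents that add atoms: none
Why: Copper-catalysed SN2 opening of a terminal epoxide by a Grignard reagent (organocuprate epoxide opening) should occur at the CH2 terminus, so the carbinol carbon (C4) keeps the spatial arrangement of 1 (only its descriptor changes) and the C5–C6 allyl arm is installed.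

Step 2
Reactants: 3 ethyl (3S)-3-hydroxyhex-5-enoate
Product: 5 ethyl (2S,3S)-3-hydroxy-2-methylhex-5-enoate, via dilithium dianion 4 (not isolated)
Conditions: LiN(iPr)2 (2.2 equiv), THF, −78 to −20 °C; MeI, DMPU, −78 to 0 °C
Reagents that add atoms: iodomethane, CI
Why: Fráter–Seebach alkylation, in which the lithium-chelated alkoxide–enolate 4 should be methylated on the face remote from the allyl group of the carbinol carbon to give the 2,3-anti ester.

Step 3
Reactants: 5 ethyl (2S,3S)-3-hydroxy-2-methylhex-5-enoate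
Product: 7 ethyl (2S,3S)-2-[(benzyloxy)methyl]-3-hydroxy-2-methylhex-5-enoate, via dilithium dianion 6 (not isolated)
Conditions: LiN(iPr)2 (2.5 equiv), THF, −78 to −10 °C; BnOCH2Cl, DMPU, −78 to −20 °C
Reagents that add atoms: benzyl chloromethyl ether, ClCOCc1ccccc1
Why: A second Fráter–Seebach alkylation of the now fully substituted chelated enolate 6 should again bring the electrophile in anti to the C4 oxygen, so the benzyloxymethyl carbon (future C9) ends anti and the methyl syn, which sets the quaternary C3 relative to C4.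

Step 4
Reactants: 7 ethyl (2S,3S)-2-[(benzyloxy)methyl]-3-hydroxy-2-methylhex-5-enoate
Product: 8 ethyl (2S,3S)-2-[(benzyloxy)methyl]-2-methyl-3-[(triisopropylsilyl)oxy]hex-5-enoate
Conditions: iPr3SiOTf, 2,6-lutidine, CH2Cl2, 0 °C to rt
Reagents that add atoms: triisopropylsilyl trifluoromethanesulfonate, CC(C)[Si](C(C)C)(C(C)C)OS(=O)(=O)C(F)(F)F
Why: Silyl triflate silylation of a hindered secondary alcohol; the triisopropylsilyl ether is chosen because it should survive BCl3, hydride and KH and is too bulky to migrate to the C9 alkoxide later.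

Step 5
Reactants: 8 ethyl (2S,3S)-2-[(benzyloxy)methyl]-2-methyl-3-[(triisopropylsilyl)oxy]hex-5-enoate
Product: 9 ethyl (2S,3S)-2-(hydroxymethyl)-2-methyl-3-[(triisopropylsilyl)oxy]hex-5-enoate
Conditions: BCl3, CH2Cl2, −78 °C; MeOH
Reagents that add atoms: none
Why: Lewis-acid cleavage of a primary benzyl ether with BCl3 at low temperature is a standard debenzylation that should leave the terminal alkene, the ester and the hindered silyl ether untouched.

Step 6
Reactants: 9 ethyl (2S,3S)-2-(hydroxymethyl)-2-methyl-3-[(triisopropylsilyl)oxy]hex-5-enoate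
Product: 10 ethyl (2R,3S)-2-formyl-2-methyl-3-[(triisopropylsilyl)oxy]hex-5-enoate
Conditions: Dess–Martin periodinane, NaHCO3, CH2Cl2, 0 °C to rt
Reagents that add atoms: none
Why: Dess–Martin oxidation of a neopentyl primary alcohol gives the non-enolisable aldehyde (C9) under buffered conditions.

Step 7
Reactants: 10 ethyl (2R,3S)-2-formyl-2-methyl-3-[(triisopropylsilyl)oxy]hex-5-enoate; 11 2-methylallylmagnesium chloride
Product: 12 ethyl (2S,3S)-2-(1-hydroxy-3-methylbut-3-en-1-yl)-2-methyl-3-[(triisopropylsilyl)oxy]hex-5-enoate (both carbinol epimers)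
Conditions: THF, −78 °C; aq. NH4Cl
Reagents that add atoms: none
Why: Grignard 1,2-addition of the allylic reagent to the aldehyde, which is far more electrophilic than the flanking α-quaternary ethyl ester; both carbinol epimers are carried on because this centre is oxidised in the next step.

Step 8
Reactants: 12 ethyl (2S,3S)-2-(1-hydroxy-3-methylbut-3-en-1-yl)-2-methyl-3-[(triisopropylsilyl)oxy]hex-5-enoate
Product: 13 ethyl (2R,3S)-2-methyl-2-(3-methylbut-3-enoyl)-3-[(triisopropylsilyl)oxy]hex-5-enoate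
Conditions: Dess–Martin periodinane, NaHCO3, CH2Cl2, 0 °C
Reagents that add atoms: none
Why: Dess–Martin oxidation to the C9 ketone, with the bicarbonate buffer meant to keep the β,γ-unsaturated ketone from drifting into conjugation.

Step 9
Reactants: 13 ethyl (2R,3S)-2-methyl-2-(3-methylbut-3-enoyl)-3-[(triisopropylsilyl)oxy]hex-5-enoate; 14 (2-methylprop-1-en-1-yl)magnesium bromide
Product: 15 ethyl (2R,3S)-2-[(4R)-4-hydroxy-2,6-dimethylhepta-1,5-dien-4-yl]-2-methyl-3-[(triisopropylsilyl)oxy]hex-5-enoate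
Conditions: 14, CeCl3 (anhydrous), THF, −78 °C; then 13, −78 to −40 °C; aq. NH4Cl
Reagents that add atoms: none
Why: Organocerium 1,2-addition to a hindered, enolisable ketone under Cram-chelate control: the metal bridges the ketone and ester carbonyls, C3 then shows its methyl on one face and the bulky silyloxy-bearing C4 chain on the other, and the alkenyl group should enter past the methyl (the Felkin–Anh model predicts the same face), which sets C9 so that the two future alkenyl groups are trans once the ring is closed.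

Step 10
Reactants: 15 ethyl (2R,3S)-2-[(4R)-4-hydroxy-2,6-dimethylhepta-1,5-dien-4-yl]-2-methyl-3-[(triisopropylsilyl)oxy]hex-5-enoate
Product: 16 ethyl (1R,2R,7S)-2-hydroxy-1,4-dimethyl-2-(2-methylprop-1-en-1-yl)-7-[(triisopropylsilyl)oxy]cyclohept-4-ene-1-carboxylate
Conditions: second-generation Grubbs catalyst (5 mol%), CH2Cl2 (0.005 M), 40 °C
Reagents that add atoms: none
Why: Ring-closing olefin metathesis between the monosubstituted C6 alkene and the 1,1-disubstituted methallyl alkene should give the trisubstituted cycloheptene (necessarily Z), while the isobutenyl group, trisubstituted and attached to a fully substituted carbon next to quaternary C3, is expected to stay a spectator.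

Step 11
Reactants: 16 ethyl (1R,2R,7S)-2-hydroxy-1,4-dimethyl-2-(2-methylprop-1-en-1-yl)-7-[(triisopropylsilyl)oxy]cyclohept-4-ene-1-carboxylate
Product: 17 (1R,6S,7R)-7-(hydroxymethyl)-3,7-dimethyl-1-(2-methylprop-1-en-1-yl)-6-[(triisopropylsilyl)oxy]cyclohept-3-en-1-ol
Conditions: LiAlH4, Et2O, 0 °C; aqueous work-up
Reagents that add atoms: none
Why: LiAlH4 reduction of the hindered ester to the primary alcohol (C2), the tertiary alkoxide and the silyl ether being inert.

Step 12
Reactants: 17 (1R,6S,7R)-7-(hydroxymethyl)-3,7-dimethyl-1-(2-methylprop-1-en-1-yl)-6-[(triisopropylsilyl)oxy]cyclohept-3-en-1-ol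
Product: 18 (1R,2R,7S)-2-hydroxy-1,4-dimethyl-2-(2-methylprop-1-en-1-yl)-7-[(triisopropylsilyl)oxy]cyclohept-4-ene-1-carbaldehyde
Conditions: Dess–Martin periodinane, NaHCO3, CH2Cl2, 0 °C
Reagents that add atoms: none
Why: Dess–Martin oxidation can only act on the primary alcohol because the tertiary allylic alcohol has no carbinol hydrogen, and the buffered neutral medium should avoid retro-aldol cleavage of the β-hydroxy aldehyde.

Step 13
Reactants: 18 (1R,2R,7S)-2-hydroxy-1,4-dimethyl-2-(2-methylprop-1-en-1-yl)-7-[(triisopropylsilyl)oxy]cyclohept-4-ene-1-carbaldehyde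
Product: 19 (1R,6S,7R)-7-[(E)-2-iodoethenyl]-3,7-dimethyl-1-(2-methylprop-1-en-1-yl)-6-[(triisopropylsilyl)oxy]cyclohept-3-en-1-ol
Conditions: CrCl2, CHI3, THF/1,4-dioxane, 0 °C to rt
Reagents that add atoms: iodoform, IC(I)I
Why: Takai olefination (gem-dichromium reagent from CHI3 and CrCl2) should convert the hindered aldehyde into the E alkenyl iodide, adding C1, under non-basic conditions that spare the free tertiary alcohol.

Step 14
Reactants: 19 (1R,6S,7R)-7-[(E)-2-iodoethenyl]-3,7-dimethyl-1-(2-methylprop-1-en-1-yl)-6-[(triisopropylsilyl)oxy]cyclohept-3-en-1-ol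
Product: 20 (1R,6S,7R)-7-{(E)-2-[(4-methoxybenzyl)oxy]ethenyl}-3,7-dimethyl-1-(2-methylprop-1-en-1-yl)-6-[(triisopropylsilyl)oxy]cyclohept-3-en-1-ol
Conditions: CuI (15 mol%), 3,4,7,8-tetramethyl-1,10-phenanthroline (30 mol%), Cs2CO3, 4-MeOC6H4CH2OH, toluene, 80 °C
Reagents that add atoms: 4-methoxybenzyl alcohol, COc1ccc(CO)cc1
Why: Copper-catalysed Ullmann-type C–O coupling of an alkenyl iodide with a primary alcohol proceeds with retention of alkene geometry, so the E enol ether needed for the key step should result, and carbonate is too weak a base to form the tertiary alkoxide prematurely.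

Step 15
Reactants: 20 (1R,6S,7R)-7-{(E)-2-[(4-methoxybenzyl)oxy]ethenyl}-3,7-dimethyl-1-(2-methylprop-1-en-1-yl)-6-[(triisopropylsilyl)oxy]cyclohept-3-en-1-ol
Product: 23 (3Z,6S,7E,9R)-9-[(4-methoxybenzyl)oxy]-3,7,10,10-tetramethyl-6-[(triisopropylsilyl)oxy]cycloundeca-3,7-dien-1-one, via potassium alkoxide 21 (not isolated), via potassium enolate 22 (not isolated)
Conditions: KH, 18-crown-6, THF, 0 °C to rt; AcOH/THF, −78 °C
Reagents that add atoms: none
Why: KH with 18-crown-6 converts the C9 hydroxyl into the crown-separated alkoxide 21, whose oxyanion weakens the congested C3–C9 bond so that a concerted [3,3] shift over C1=C2–C3–C9–C10=C11 breaks it, joins C1 to C11 and leaves the C9 enolate 22, which is protonated cold to 23. The reaction type is the anionic oxy-Cope rearrangement of trans-1,2-dialkenylcycloalkanols, an established four-carbon ring expansion. No macrocyclisation is involved: the 11-membered ring is the seven-membered ring plus C1, C2, C10 and C11, and it emerges by ring expansion as the bond common to the cycloheptene and the pericyclic array gives way, with the enolate as the thermodynamic sink. The trans disposition of the two alkenyl groups admits one chair, with the ring bonds C3–C4 and C9–C8 equatorial and the C3 methyl axial, so C4 ends trans to C1 on the new alkene (E); in this chair the E enol ether keeps its alkoxy group equatorial and offers C11 the face of C1 that gives 1R, while C4 (S) is a spectator and the Z C6=C7 alkene passes through unchanged. Two selectivities are needed: the array through C1=C2 must win over the second oxido-diene C6=C7–C8–C9–C10=C11, which can only react through a bridged boat and would break the less substituted C8–C9 bond, and the kinetic enolate must be quenched at −78 °C so that the C6=C7 alkene does not move into conjugation with the new ketone.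

Step 16
Reactants: 23 (3Z,6S,7E,9R)-9-[(4-methoxybenzyl)oxy]-3,7,10,10-tetramethyl-6-[(triisopropylsilyl)oxy]cycloundeca-3,7-dien-1-one
Product: 24 tosylhydrazone of 23 at C9 (C=N isomers)
Conditions: TsNHNH2, EtOH, 40 °C
Reagents that add atoms: 4-methylbenzenesulfonohydrazide, Cc1ccc(cc1)S(=O)(=O)NN
Why: Condensation of the ketone with tosylhydrazide to the tosylhydrazone under near-neutral conditions that should leave the β,γ-alkene in place.

Step 17
Reactants: 24 tosylhydrazone of 23
Product: 26 (1R,2E,4S,6Z)-1-[(4-methoxybenzyl)oxy]-3,7,11,11-tetramethyl-4-[(triisopropylsilyl)oxy]cycloundeca-2,6-diene (target numbering), via N-boryl hydrazide 25 (not isolated)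
Conditions: catecholborane, CHCl3, 0 °C; NaOAc·3H2O, 60 °C
Reagents that add atoms: none
Why: Tosylhydrazone reduction with catecholborane (a mild Wolff–Kishner-type deoxygenation): B–H adds across C=N to give 25, acetate then releases sulfinate and the diazene loses N2 to leave CH2 at C9, and since C9 is not allylic no alkene transposition is expected.

Step 18
Reactants: 26 (1R,2E,4S,6Z)-1-[(4-methoxybenzyl)oxy]-3,7,11,11-tetramethyl-4-[(triisopropylsilyl)oxy]cycloundeca-2,6-diene
Product: 27 (1R,2E,4S,6Z)-3,7,11,11-tetramethyl-4-[(triisopropylsilyl)oxy]cycloundeca-2,6-dien-1-ol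
Conditions: DDQ, CH2Cl2/pH 7 buffer, 0 °C
Reagents that add atoms: none
Why: Oxidative cleavage of the 4-methoxybenzyl ether with DDQ via the benzylic cation and its hemiacetal should free the C1 alcohol without touching the silyl ether or the trisubstituted alkenes.

Step 19
Reactants: 28 vanillic acid
Product: 30 4-[(tert-butyldimethylsilyl)oxy]-3-methoxybenzoic acid, via bis(silyl) vanillate 29 (not isolated)
Conditions: tBuMe2SiCl, imidazole, DMF, rt; then AcOH/THF/H2O, rt
Reagents that add atoms: tert-butyldimethylsilyl chloride, CC(C)(C)[Si](C)(C)Cl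
Why: Silylation of both the phenol and the carboxyl group followed by selective hydrolysis of the labile silyl ester, which leaves the aryl silyl ether in place.

Step 20
Reactants: 27 (1R,2E,4S,6Z)-3,7,11,11-tetramethyl-4-[(triisopropylsilyl)oxy]cycloundeca-2,6-dien-1-ol; 30 4-[(tert-butyldimethylsilyl)oxy]-3-methoxybenzoic acid
Product: 32 (1R,2E,4S,6Z)-3,7,11,11-tetramethyl-4-[(triisopropylsilyl)oxy]cycloundeca-2,6-dien-1-yl 4-[(tert-butyldimethylsilyl)oxy]-3-methoxybenzoate, via mixed anhydride 31 (not isolated)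
Conditions: 30, 2,4,6-Cl3C6H2COCl, Et3N, THF, rt; then 27, DMAP, toluene, rt to 50 °C
Reagents that add atoms: none
Why: Yamaguchi esterification, in which DMAP transfers the less hindered aroyl group of mixed anhydride 31 to the hindered secondary allylic alcohol with retention at C1.

Step 21
Reactants: 32 (1R,2E,4S,6Z)-3,7,11,11-tetramethyl-4-[(triisopropylsilyl)oxy]cycloundeca-2,6-dien-1-yl 4-[(tert-butyldimethylsilyl)oxy]-3-methoxybenzoate
Product: 33 (1R,2E,4S,6Z)-4-hydroxy-3,7,11,11-tetramethylcycloundeca-2,6-dien-1-yl 4-hydroxy-3-methoxybenzoate (CNP0234435.1)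
Conditions: Bu4NF, AcOH, THF, 0 °C to rt
Reagents that add atoms: none
Why: Fluoride-induced cleavage of both Si–O bonds (secondary silyl ether and aryl silyl ether), buffered with acetic acid so that the aryl ester survives, while the E alkene between C1 and C4 rules out acyl migration.

**Compound list**

1 | ethyl 2-[(2R)-oxiran-2-yl]acetate (ethyl (R)-3,4-epoxybutanoate) | CCOC(=O)C[C@@H]1CO1 | starting material
2 | vinylmagnesium bromide | C=C[Mg]Br | starting material
3 | ethyl (3S)-3-hydroxyhex-5-enoate | CCOC(=O)C[C@@H](O)CC=C | intermediate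
4 | dilithium alkoxide–enolate of 3 | CCOC(O[Li])=C[C@@H](O[Li])CC=C | intermediate
5 | ethyl (2S,3S)-3-hydroxy-2-methylhex-5-enoate | CCOC(=O)[C@@H](C)[C@@H](O)CC=C | intermediate
6 | dilithium alkoxide–enolate of 5 | CCOC(O[Li])=C(C)[C@@H](O[Li])CC=C | intermediate
7 | ethyl (2S,3S)-2-[(benzyloxy)methyl]-3-hydroxy-2-methylhex-5-enoate | CCOC(=O)[C@@](C)(COCc1ccccc1)[C@@H](O)CC=C | intermediate
8 | ethyl (2S,3S)-2-[(benzyloxy)methyl]-2-methyl-3-[(triisopropylsilyl)oxy]hex-5-enoate | CCOC(=O)[C@@](C)(COCc1ccccc1)[C@@H](O[Si](C(C)C)(C(C)C)C(C)C)CC=C | intermediate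
9 | ethyl (2S,3S)-2-(hydroxymethyl)-2-methyl-3-[(triisopropylsilyl)oxy]hex-5-enoate | CCOC(=O)[C@@](C)(CO)[C@@H](O[Si](C(C)C)(C(C)C)C(C)C)CC=C | intermediate
10 | ethyl (2R,3S)-2-formyl-2-methyl-3-[(triisopropylsilyl)oxy]hex-5-enoate | CCOC(=O)[C@@](C)(C=O)[C@@H](O[Si](C(C)C)(C(C)C)C(C)C)CC=C | intermediate
11 | 2-methylallylmagnesium chloride | C=C(C)C[Mg]Cl | starting material
12 | ethyl (2S,3S)-2-(1-hydroxy-3-methylbut-3-en-1-yl)-2-methyl-3-[(triisopropylsilyl)oxy]hex-5-enoate, both carbinol epimers | CCOC(=O)[C@@](C)(C(O)CC(C)=C)[C@@H](O[Si](C(C)C)(C(C)C)C(C)C)CC=C | intermediate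
13 | ethyl (2R,3S)-2-methyl-2-(3-methylbut-3-enoyl)-3-[(triisopropylsilyl)oxy]hex-5-enoate | CCOC(=O)[C@@](C)(C(=O)CC(C)=C)[C@@H](O[Si](C(C)C)(C(C)C)C(C)C)CC=C | intermediate
14 | (2-methylprop-1-en-1-yl)magnesium bromide | CC(C)=C[Mg]Br | starting material
15 | ethyl (2R,3S)-2-[(4R)-4-hydroxy-2,6-dimethylhepta-1,5-dien-4-yl]-2-methyl-3-[(triisopropylsilyl)oxy]hex-5-enoate | CCOC(=O)[C@@](C)([C@](O)(C=C(C)C)CC(C)=C)[C@@H](O[Si](C(C)C)(C(C)C)C(C)C)CC=C | intermediate
16 | ethyl (1R,2R,7S)-2-hydroxy-1,4-dimethyl-2-(2-methylprop-1-en-1-yl)-7-[(triisopropylsilyl)oxy]cyclohept-4-ene-1-carboxylate | O[C@@]1(C=C(C)C)CC(C)=CC[C@H](O[Si](C(C)C)(C(C)C)C(C)C)[C@@]1(C)C(=O)OCC | intermediate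
17 | (1R,6S,7R)-7-(hydroxymethyl)-3,7-dimethyl-1-(2-methylprop-1-en-1-yl)-6-[(triisopropylsilyl)oxy]cyclohept-3-en-1-ol | O[C@@]1(C=C(C)C)CC(C)=CC[C@H](O[Si](C(C)C)(C(C)C)C(C)C)[C@@]1(C)CO | intermediate
18 | (1R,2R,7S)-2-hydroxy-1,4-dimethyl-2-(2-methylprop-1-en-1-yl)-7-[(triisopropylsilyl)oxy]cyclohept-4-ene-1-carbaldehyde | O[C@@]1(C=C(C)C)CC(C)=CC[C@H](O[Si](C(C)C)(C(C)C)C(C)C)[C@@]1(C)C=O | intermediate
19 | (1R,6S,7R)-7-[(E)-2-iodoethenyl]-3,7-dimethyl-1-(2-methylprop-1-en-1-yl)-6-[(triisopropylsilyl)oxy]cyclohept-3-en-1-ol | O[C@@]1(C=C(C)C)CC(C)=CC[C@H](O[Si](C(C)C)(C(C)C)C(C)C)[C@@]1(C)/C=C/I | intermediate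
20 | (1R,6S,7R)-7-{(E)-2-[(4-methoxybenzyl)oxy]ethenyl}-3,7-dimethyl-1-(2-methylprop-1-en-1-yl)-6-[(triisopropylsilyl)oxy]cyclohept-3-en-1-ol (oxy-Cope precursor) | O[C@@]1(C=C(C)C)CC(C)=CC[C@H](O[Si](C(C)C)(C(C)C)C(C)C)[C@@]1(C)/C=C/OCc2ccc(OC)cc2 | intermediate
21 | potassium alkoxide of 20 | [K+].[O-][C@@]1(C=C(C)C)CC(C)=CC[C@H](O[Si](C(C)C)(C(C)C)C(C)C)[C@@]1(C)/C=C/OCc2ccc(OC)cc2 | intermediate
22 | potassium C9 enolate of 23 (C9=C10, C8 and C11 trans) | [K+].COc1ccc(CO[C@@H]2/C=C(\C)[C@@H](O[Si](C(C)C)(C(C)C)C(C)C)C/C=C(/C)C/C([O-])=C/C2(C)C)cc1 | intermediate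
23 | (3Z,6S,7E,9R)-9-[(4-methoxybenzyl)oxy]-3,7,10,10-tetramethyl-6-[(triisopropylsilyl)oxy]cycloundeca-3,7-dien-1-one | COc1ccc(CO[C@@H]2/C=C(\C)[C@@H](O[Si](C(C)C)(C(C)C)C(C)C)C/C=C(/C)CC(=O)CC2(C)C)cc1 | intermediate
24 | tosylhydrazone of 23 at C9 | COc1ccc(CO[C@@H]2/C=C(\C)[C@@H](O[Si](C(C)C)(C(C)C)C(C)C)C/C=C(/C)CC(=NNS(=O)(=O)c3ccc(C)cc3)CC2(C)C)cc1 | intermediate
25 | N-(1,3,2-benzodioxaborol-2-yl) N'-tosyl hydrazide at C9 (from B–H addition to 24) | COc1ccc(CO[C@@H]2/C=C(\C)[C@@H](O[Si](C(C)C)(C(C)C)C(C)C)C/C=C(/C)CC(N(NS(=O)(=O)c3ccc(C)cc3)B3Oc4ccccc4O3)CC2(C)C)cc1 | intermediate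
26 | (1R,2E,4S,6Z)-1-[(4-methoxybenzyl)oxy]-3,7,11,11-tetramethyl-4-[(triisopropylsilyl)oxy]cycloundeca-2,6-diene | COc1ccc(CO[C@@H]2/C=C(\C)[C@@H](O[Si](C(C)C)(C(C)C)C(C)C)C/C=C(/C)CCCC2(C)C)cc1 | intermediate
27 | (1R,2E,4S,6Z)-3,7,11,11-tetramethyl-4-[(triisopropylsilyl)oxy]cycloundeca-2,6-dien-1-ol | O[C@@H]1/C=C(\C)[C@@H](O[Si](C(C)C)(C(C)C)C(C)C)C/C=C(/C)CCCC1(C)C | intermediate
28 | vanillic acid | COc1cc(C(=O)O)ccc1O | starting material
29 | tert-butyldimethylsilyl 4-[(tert-butyldimethylsilyl)oxy]-3-methoxybenzoate | COc1cc(C(=O)O[Si](C)(C)C(C)(C)C)ccc1O[Si](C)(C)C(C)(C)C | intermediate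
30 | 4-[(tert-butyldimethylsilyl)oxy]-3-methoxybenzoic acid | COc1cc(C(=O)O)ccc1O[Si](C)(C)C(C)(C)C | intermediate
31 | 4-[(tert-butyldimethylsilyl)oxy]-3-methoxybenzoic 2,4,6-trichlorobenzoic anhydride | COc1cc(C(=O)OC(=O)c2c(Cl)cc(Cl)cc2Cl)ccc1O[Si](C)(C)C(C)(C)C | intermediate
32 | (1R,2E,4S,6Z)-3,7,11,11-tetramethyl-4-[(triisopropylsilyl)oxy]cycloundeca-2,6-dien-1-yl 4-[(tert-butyldimethylsilyl)oxy]-3-methoxybenzoate | COc1cc(C(=O)O[C@@H]2/C=C(\C)[C@@H](O[Si](C(C)C)(C(C)C)C(C)C)C/C=C(/C)CCCC2(C)C)ccc1O[Si](C)(C)C(C)(C)C | intermediate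
33 | (1R,2E,4S,6Z)-4-hydroxy-3,7,11,11-tetramethylcycloundeca-2,6-dien-1-yl 4-hydroxy-3-methoxybenzoate | COc1cc(C(=O)O[C@@H]2/C=C(\C)[C@@H](O)C/C=C(/C)CCCC2(C)C)ccc1O | target

**Step count and risks**

Total step count: 21. Longest linear sequence: 20 steps (steps 1–18, 20 and 21, from 1); step 19 is the one-step side branch from vanillic acid.

Steps most likely to fail:

1. Step 15. The bond between the alkoxy-bearing C1 and the fully substituted C11 may form too slowly. The alkoxide could then fragment heterolytically at C3–C9 (retro-aldol-type cleavage), or the enolate could equilibrate so that the C6=C7 alkene slips into conjugation. The fallback sets out from 20 and returns at 23. Compound 20 is silylated with N-(trimethylsilyl)imidazole to the trimethylsilyl ether of 20, F1. F1 is heated in degassed o-dichlorobenzene at about 180–200 °C in base-washed glassware, where the neutral siloxy-Cope rearrangement through the same chair should give the ring-expanded trimethylsilyl enol ether, F2. Methanolysis of F2 (K2CO3, MeOH, 0 °C) gives ketone 23.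

2. Step 14. Oxidative addition of the neopentyl-type alkenyl iodide at copper may be slow, so that dehydroiodination to the alkyne or proto-deiodination outruns C–O bond formation. The fallback sets out from 18 and returns at 20. Aldehyde 18 is treated with CrCl2, LiI and 2-(dichloromethyl)-4,4,5,5-tetramethyl-1,3,2-dioxaborolane in THF (boron variant of the Takai olefination) to give the (E)-alkenylboronic ester, F3. F3 is coupled with 4-methoxybenzyl alcohol under Cu(OAc)2, Et3N and air at rt (Chan–Lam-type oxidative C–O coupling, retention of geometry) to give 20.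

3. Step 10. The ruthenium carbene formed at C6 may cyclise onto the isobutenyl alkene (six-membered ring with loss of 2-methylpropene) instead of the methallyl alkene. The fallback sets out from 15 and returns at 16. The tertiary alcohol of 15 is capped with N-(trimethylsilyl)imidazole to the trimethylsilyl ether of 15, F4, which buries the isobutenyl alkene. Ring-closing metathesis of F4 under the conditions of step 10 should then give the silylated cycloheptene, F5. Methanolysis of F5 (K2CO3, MeOH, 0 °C) returns 16.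

**Further compounds**

F1 | step 15 | trimethylsilyl ether of 20 at the C9 oxygen | C[Si](C)(C)O[C@@]1(C=C(C)C)CC(C)=CC[C@H](O[Si](C(C)C)(C(C)C)C(C)C)[C@@]1(C)/C=C/OCc2ccc(OC)cc2
F2 | step 15 | ring-expanded C9 trimethylsilyl enol ether of 23 (C9=C10, C8 and C11 trans) | COc1ccc(CO[C@@H]2/C=C(\C)[C@@H](O[Si](C(C)C)(C(C)C)C(C)C)C/C=C(/C)C/C(O[Si](C)(C)C)=C/C2(C)C)cc1
F3 | step 14 | (1R,6S,7R)-3,7-dimethyl-1-(2-methylprop-1-en-1-yl)-7-[(E)-2-(4,4,5,5-tetramethyl-1,3,2-dioxaborolan-2-yl)ethenyl]-6-[(triisopropylsilyl)oxy]cyclohept-3-en-1-ol | O[C@@]1(C=C(C)C)CC(C)=CC[C@H](O[Si](C(C)C)(C(C)C)C(C)C)[C@@]1(C)/C=C/B2OC(C)(C)C(C)(C)O2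
F4 | step 10 | trimethylsilyl ether of 15 at the tertiary oxygen | CCOC(=O)[C@@](C)([C@](O[Si](C)(C)C)(C=C(C)C)CC(C)=C)[C@@H](O[Si](C(C)C)(C(C)C)C(C)C)CC=C
F5 | step 10 | trimethylsilyl ether of 16 at the tertiary oxygen | C[Si](C)(C)O[C@@]1(C=C(C)C)CC(C)=CC[C@H](O[Si](C(C)C)(C(C)C)C(C)C)[C@@]1(C)C(=O)OCC
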